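All runs are simulated from invented constants.

Time is the cheap half of this hunch. The zeta run has the same equivalents as the new flask, and its charge of 1.8 M against 1.2 M would run its clock faster by a factor of 1.50 if each step takes two partners. Its highest reading of complex with one exchanged, at 3.00 min, on that footing lands at 0.0750 h in the new flask.

| flask | starting complex | incoming ligand | remark | time |
|---|---|---|---|---|
| delta | 1.2 M | 0.45 equiv | run made earlier |  |
| beta | 1.2 M | 1.8 equiv | run made earlier |  |
| zeta | 1.8 M | 0.90 equiv | run made earlier |  |
| flask | 1.2 M | 0.900 equiv |  | 1.0 h |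

| run | time / min | complex with one exchanged / % | complex with two exchanged / % | starting complex / % |
|---|---|---|---|---|
| delta | 0.833 | 6.3 | 0.3 | 47.3 |
| delta | 3.00 | 10.9 | 1.6 | 19.4 |
| delta | 10.0 | 11.5 | 4.5 | 6.6 |
| delta | 40.0 | 6.5 | 9.9 | 1.3 |
| beta | 0.833 | 20.9 | 2.6 | 38.4 |
| beta | 3.00 | 23.6 | 12.1 | 12.2 |
| beta | 10.0 | 9.8 | 22.8 | 3.7 |
| beta | 40.0 | 1.1 | 13.0 | 0.2 |
| zeta | 0.833 | 14.6 | 1.1 | 34.0 |
| zeta | 3.00 | 17.4 | 6.2 | 10.7 |
| zeta | 10.0 | 9.5 | 14.0 | 3.8 |
| zeta | 40.0 | 1.8 | 12.9 | 0.8 |

(readings scatter by 0.3 percentage points)

1. the best time, 1.0 h at the latest, for complex with one exchanged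
2. the amount of complex with one exchanged, in percent of the starting complex charged, at that time



The amount needs a rule of its own. Delta and beta share a charge of starting complex and lie two doublings of incoming ligand apart, with highest readings of complex with one exchanged, the intermediate of this consecutive exchange, of 11.5% and 23.6%. The doubling gain, the factor by which that highest amount grows for each doubling of the equivalents at a fixed charge of starting complex, is therefore, as read from these two runs, 1.43. The new flask stands one doubling above delta, which gives 16.5%. A highest reading can fall short of the peak it samples, and zeta itself read 17.4%, so the reckoning here is 16.5% to 17.4%.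

The forecast, on the ground “All steps look bimolecular”, gives 18% (16.8% to 19.2%) at 0.057 h (0.04 h to 0.08 h), which is higher and earlier than this reckoning.

The new flask reaches 17.9% at 0.0551 h, a gain of 1.56 over delta's highest reading against the doubling gain of 1.43.

    complex with two exchanged + incoming ligand ⇌ leaving ligand + complex with three exchanged (K = 69.0, k = 6.96 × 10⁻⁴ M⁻¹ s⁻¹)
    2 starting complex → homo dimer (k = 0.00805 M⁻¹ s⁻¹)
    complex with one exchanged + incoming ligand ⇌ leaving ligand + complex with two exchanged (K = 76.3, k = 0.00207 M⁻¹ s⁻¹)
    2 starting complex → self-condensation product (k = 1.10 × 10⁻⁵ M⁻¹ s⁻¹)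
    leaving ligand → by-product carried off (k = 0.00232 s⁻¹)
    starting complex + incoming ligand ⇌ leaving ligand + complex with one exchanged (K = 1.12, k = 0.00392 M⁻¹ s⁻¹)

Afterwards the flask loses its complex with one exchanged: at 0.236 h this complex is made at 0.176 of the rate at which it is used up, each step taken net. By 0.500 h it stands at 5.13%. Taken from 17.9% down to the neighbour flask with 0.540 equiv, the doubling gain gives 13.7%, and that neighbour flask reached at its best 13.4%.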